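The data come from a simulation for an exercise; scatter was added.

1. From 3.00 d to 5.00 d the ash run drops 0.5 percentage points, while the larch run drops 5.8 points over the same days, a much steeper fall.

| flask | solid substrate | partner | remark | time |
|---|---|---|---|---|
| ash | 0.19 M | 3 equiv | the very flask that is asked about, followed so far |  |
| larch | 0.38 M | 3 equiv | run made earlier |  |
| flask | 0.19 M | 3.00 equiv |  | 12 d |

| ash: time / d | ash: single product / % | larch: time / d | larch: single product / % |
|---|---|---|---|
| 0.417 | 22.3 | 1.04 | 54.1 |
| 0.625 | 37.5 | 1.67 | 68.4 |
| 0.833 | 49.1 | 2.00 | 70.0 |
| 1.25 | 61.3 | 3.00 | 68.7 |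
| 2.08 | 69.1 | 5.00 | 62.9 |
| 3.00 | 69.8 | 8.00 | 55.7 |
| 5.00 | 69.3 | 12.0 | 49.2 |

(each reading ± 0.5 percentage points)

- as a solid, counted per litre of solution: solid substrate
- the analysis behind the earlier runs scatters by 0.5 percentage points, standard deviation
- at the start none of the solid substrate is in solution

- equivalents of partner to solid substrate, everything else as given, that leave most single product at 12 d
- the amount of single product then, in percent of the solid substrate charged
- the amount of single product with the amounts as given

2. The first way reads the ash tail directly. Its slope of 0.00359 d⁻¹, carried on from the reading at 5.00 d, leaves 67.6% at 12 d.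

3. The second way assumes that single product is lost in a step first order in it and in partner, with partner held as charged (a pseudo-first-order view). Then d[single product]/dt = −κ[partner][single product], which integrates to an exponential. The loss constant κ, the logarithmic fall per day per mole per litre of partner charged, comes from the larch run between 5.00 d and 12.0 d, well past its top: 0.0308 L mol⁻¹ d⁻¹.

4. For the ash flask this gives 0.0175 d⁻¹, and so 61.3% at 12 d.

5. The two ways part by 6.3 points. The first one cheats: its drop is no larger than the scatter of 0.5 points, and it lies beside a top, where formation offsets loss. This reckoning therefore commits to the second number. Since the loss per day follows [partner], it also places the best charge below 3.00 equiv.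

6. The forecast says 2.5 equiv, 70% and 68.5%, on the ground “The loss is strongly concentration-dependent or threshold-like”; its 68.5% stands above the reckoning here.

7. The flask gives 1.50 equiv, 70.5% and 60.0%.

    starting material + partner → single product + released group (k = 0.120 L mol⁻¹ h⁻¹)
    starting material + partner → other mono adduct + released group (k = 0.0390 L mol⁻¹ h⁻¹)
    partner + single product → bis adduct + released group (k = 0.00260 L mol⁻¹ h⁻¹)
    partner + other mono adduct → bis adduct + released group (k = 0.0820 L mol⁻¹ h⁻¹)
    solid substrate ⇌ starting material, rate k5*(cs5 - [starting material]) while solid is left; crystals form when [starting material] > cs5 (solubility = 0.170 M, k = 0.150 h⁻¹)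

8. Between 6.00 d and 12.0 d single product in the flask falls at 0.0193 d⁻¹, beside the reckoned 0.0175 d⁻¹. The neighbour with 0.47 M of solid substrate, at the same equivalents, keeps κ, and with its [partner] as charged the loss rate κ[partner] comes to 0.0434 d⁻¹. Starting from the larch top of 70.0% at 2.00 d, that leaves 45.3% at 12 d. That neighbour holds 44.5% single product, and bis adduct is its largest share at 55.5%.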